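The synthesis rests on cutting the C7–C8 bond. The homoallylic alcohol array C13=C11–C7–C8–OH, where the α-methylene-γ-butyrolactone (O–C6–C7–C11–C12) meets the ten-membered carbocycle (C1–C10), is the retron of a carbonyl allylation with allylic transposition. One intramolecular Hosomi–Sakurai reaction should close the ten-membered ring, set C7 and C8 and unveil the exocyclic C11=C13 methylene. Its precursor is an open chain: the C8 aldehyde (C9 already esterified, C14 held as a silyl ether) is tethered through the two ring-cis trisubstituted olefins to a 5-substituted 3-[(trimethylsilyl)methyl]furan-2(5H)-one, assembled from neryl acetate, (S)-glyceraldehyde acetonide and divinylzinc.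

Key step: step 15

Remark: atom labels C1–C15 follow germacranolide numbering (ring C1–C10, lactone O–C6 and C7–C11(=C13)–C12(=O), C14 on C10, C15 on C4) and are kept for all intermediates; (S)-glyceraldehyde acetonide and (R)-2-methylbutanoic acid are taken as purchasable.

Step 1
Reactants: 1 neryl acetate
Product: 3 (2Z)-3-methyl-6-oxohex-2-en-1-yl acetate, via secondary ozonide 2 (not isolated)
Conditions: O3 (1 equiv, Sudan Red 7B end point), CH2Cl2, −78 °C; Me2S, −78 °C to rt
Reagents that add atoms: ozone, [O-][O+]=O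
Why: Ozonolysis with reductive work-up; the terminal trisubstituted olefin is more electron-rich than the C4=C5 olefin, which the allylic acetate deactivates, so one equivalent of ozone should cleave it selectively and leave the Z geometry of C4=C5 untouched.

Step 2
Reactants: 3 (2Z)-3-methyl-6-oxohex-2-en-1-yl acetate; 4 (triphenylphosphoranylidene)acetaldehyde
Product: 5 (2Z,6E)-3-methyl-8-oxoocta-2,6-dien-1-yl acetate
Conditions: toluene, 80 °C
Reagents that add atoms: none
Why: Wittig reaction with a stabilised formyl ylide should give the (E)-enal and brings in C10 and C14.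

Step 3
Reactants: 5 (2Z,6E)-3-methyl-8-oxoocta-2,6-dien-1-yl acetate
Product: 6 (2Z,6Z)-7-iodo-3-methyl-8-oxoocta-2,6-dien-1-yl acetate
Conditions: I2, K2CO3, DMAP (cat.), THF/H2O, rt
Reagents that add atoms: iodine, II
Why: Baylis–Hillman-type α-iodination (DMAP conjugate addition, iodination of the enolate, elimination) should give the (Z)-α-iodoenal, with iodine cis to C2 and the formyl group trans to it, the geometry later needed at C1=C10.

Step 4
Reactants: 6 (2Z,6Z)-7-iodo-3-methyl-8-oxoocta-2,6-dien-1-yl acetate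
Product: 7 (2Z,6Z)-8-hydroxy-7-iodo-3-methylocta-2,6-dien-1-yl acetate
Conditions: NaBH4, CeCl3·7H2O, MeOH, −40 °C
Reagents that add atoms: none
Why: Luche 1,2-reduction of the enal should leave the vinyl iodide, the acetate and both olefin geometries intact.

Step 5
Reactants: 7 (2Z,6Z)-8-hydroxy-7-iodo-3-methylocta-2,6-dien-1-yl acetate
Product: 8 (2Z,6Z)-8-[(tert-butyldiphenylsilyl)oxy]-7-iodo-3-methylocta-2,6-dien-1-yl acetate
Conditions: TBDPSCl, imidazole, CH2Cl2, 0 °C to rt
Reagents that add atoms: tert-butyl(chloro)diphenylsilane, CC(C)(C)[Si](Cl)(c1ccccc1)c1ccccc1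
Why: Standard silylation of the primary allylic alcohol; the robust silyl ether keeps C14 at the alcohol level until the end, so that no enal competes in the ring closure.

Step 6
Reactants: 8 (2Z,6Z)-8-[(tert-butyldiphenylsilyl)oxy]-7-iodo-3-methylocta-2,6-dien-1-yl acetate; 9 (4S)-2,2-dimethyl-1,3-dioxolane-4-carbaldehyde
Product: 10 (2Z,6Z)-8-[(tert-butyldiphenylsilyl)oxy]-7-{(R)-[(4S)-2,2-dimethyl-1,3-dioxolan-4-yl](hydroxy)methyl}-3-methylocta-2,6-dien-1-yl acetate
Conditions: CrCl2, NiCl2 (cat.), DMSO, rt
Reagents that add atoms: none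
Why: Nozaki–Hiyama–Kishi coupling: the alkenylchromium forms with retention of olefin geometry (C9 ends cis to C2) and should add to the α-alkoxy aldehyde in the Felkin–Anh sense, anti to the dioxolane C–O bond, which sets C9 as R; the acetate is tolerated.

Step 7
Reactants: 10 the (9R)-allylic alcohol; 11 (2R)-2-methylbutanoic acid
Product: 12 O9-[(2R)-2-methylbutanoate] of 10
Conditions: EDC·HCl, DMAP, CH2Cl2, 0 °C to rt
Reagents that add atoms: none
Why: Steglich esterification of the secondary allylic alcohol installs the side chain with its stereocentre taken from the acid and does not touch C9.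

Step 8
Reactants: 12 O9-[(2R)-2-methylbutanoate] of 10
Product: 13 primary allylic alcohol (12 without the O6 acetyl group)
Conditions: K2CO3, MeOH, 0 °C
Reagents that add atoms: none
Why: Base-catalysed transesterification; the unhindered primary acetate should be methanolysed far faster than the α-branched ester of the hindered secondary C9 alcohol.

Step 9
Reactants: 13 primary allylic alcohol
Product: 14 (Z)-enal (C6 aldehyde)
Conditions: MnO2, CH2Cl2, rt
Reagents that add atoms: none
Why: MnO2 oxidises the allylic alcohol to the enal under neutral conditions and, as in the nerol to neral oxidation, should retain the Z geometry of C4=C5.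

Step 10
Reactants: 14 (Z)-enal
Product: 15 (6S)-vinyl carbinol
Conditions: divinylzinc, (−)-MIB [(2S)-3-exo-morpholinoisoborneol] (10 mol %), toluene, −20 °C; aqueous work-up
Reagents that add atoms: divinylzinc, C=C[Zn]C=C
Why: Amino-alcohol-catalysed addition of a vinylzinc reagent to an aldehyde (Noyori–Oppolzer type); the (−)-MIB–zinc complex should deliver the vinyl group to the si face and set C6 as S, and any minor C6 epimer is a separable diastereomer.

Step 11
Reactants: 16 ethyl 2-[(trimethylsilyl)methyl]prop-2-enoate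
Product: 17 2-[(trimethylsilyl)methyl]prop-2-enoic acid
Conditions: LiOH, THF/H2O, rt; 1 M HCl, 0 °C
Reagents that add atoms: lithium hydroxide, [Li+].[OH-]
Why: Simple saponification; the ester-conjugated allylsilane is stable to aqueous base and to brief cold acidification.

Step 12
Reactants: 15 (6S)-vinyl carbinol; 17 2-[(trimethylsilyl)methyl]prop-2-enoic acid
Product: 18 O6-{2-[(trimethylsilyl)methyl]acrylate} of 15
Conditions: EDC·HCl, DMAP (cat.), CH2Cl2, 0 °C
Reagents that add atoms: none
Why: Steglich esterification of the bis-allylic alcohol under mild conditions proceeds at oxygen, so C6 keeps its configuration.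

Step 13
Reactants: 18 O6-{2-[(trimethylsilyl)methyl]acrylate} of 15
Product: 19 (5R)-5-substituted 3-[(trimethylsilyl)methyl]furan-2(5H)-one
Conditions: second-generation Hoveyda–Grubbs catalyst (5 mol %), toluene, 80 °C
Reagents that add atoms: none
Why: Ring-closing metathesis: the catalyst loads on the monosubstituted vinyl group and closes the five-membered ring onto the 1,1-disubstituted acrylate while the hindered trisubstituted olefins stay out, which gives the butenolide with C7=C11 in the ring and silicon on C13.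

Step 14
Reactants: 19 (5R)-butenolide acetonide
Product: 21 C8 aldehyde, via diol 20 (not isolated)
Conditions: H5IO6, EtOAc, 0 °C to rt
Reagents that add atoms: none
Why: Periodic acid hydrolyses the terminal acetonide and cleaves the liberated 1,2-diol in the same flask (glycol cleavage), which unmasks the α-acyloxy aldehyde without base, so C9 and C6 should not epimerise and the ester has no time to migrate.

Step 15
Reactants: 21 C8 aldehyde
Product: 22 (6R,7R,8S,9R)-macrocycle, 14-O-TBDPS ether of the 14-alcohol
Conditions: BF3·OEt2, CH2Cl2 (1 mM, slow addition of 21), −78 to −40 °C; aq. NaHCO3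
Reagents that add atoms: none
Why: BF3 activates the C8 aldehyde and C7, the γ-carbon of the ester-substituted allylsilane, attacks it in an SE2' sense; the β-silyl cation at C11 then loses Me3Si, which moves the double bond from C7=C11 to C11=C13 and unveils the α-methylene lactone. The closest known reaction type is the intramolecular Hosomi–Sakurai allylation of 2-(silylmethyl)acrylate-type allylsilanes with aldehydes, which gives carbocycle-fused α-methylene-γ-butyrolactones. The ten-membered carbocycle closes in a 10-exo-trig mode at the aldehyde carbon (O8 outside the new ring), and the two ring-cis olefins C4=C5 and C1=C10 pre-fold the chain. C7 is set by C6: the aldehyde, tethered through C5, should reach C7 on the butenolide face opposite to the C5 substituent, which gives the trans ring fusion. C8 is set by C9 in an open, non-chelated transition state of polar Felkin–Anh type, with the C9–O bond anti to the forming bond and the carbonyl oxygen gauche to C10, which gives 8S; a closed, metal-bridged Barbier-type transition state would hold O8 over C13 and is expected to give the 8-epimer, which is why silicon and a monodentate Lewis acid are chosen. The step needs the deactivated allylsilane to win over the C4=C5 olefin and over intermolecular reaction; this is secured by the very electrophilic α-acyloxy aldehyde, by keeping C14 as a silyl ether and not an enal, and by high dilution at low temperature.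

Step 16
Reactants: 22 (6R,7R,8S,9R)-macrocycle silyl ether
Product: 23 14-alcohol (8,14-diol 9-ester)
Conditions: HF·pyridine, pyridine, THF, 0 °C to rt
Reagents that add atoms: none
Why: Fluoride cleavage of the silyl ether under buffered acidic conditions forms no alkoxide, so neither acyl migration from O9 to O8 nor conjugate addition to the methylene lactone should occur.

Step 17
Reactants: 23 14-alcohol
Product: 24 target CNP0256845.2
Conditions: MnO2, CH2Cl2, rt
Reagents that add atoms: none
Why: MnO2 oxidises only the primary allylic alcohol at C14 to the enal; the secondary C8 alcohol is not allylic and should survive.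

Compound list
1 | neryl acetate, (2Z)-3,7-dimethylocta-2,6-dien-1-yl acetate | CC(C)=CCC/C(C)=C\COC(C)=O | starting material
2 | secondary ozonide of 1 (3,3-dimethyl-1,2,4-trioxolane formed at the terminal olefin) | CC1(C)OOC(CC/C(C)=C\COC(C)=O)O1 | intermediate
3 | (2Z)-3-methyl-6-oxohex-2-en-1-yl acetate | O=CCC/C(C)=C\COC(C)=O | intermediate
4 | (triphenylphosphoranylidene)acetaldehyde | O=CC=P(c1ccccc1)(c1ccccc1)c1ccccc1 | starting material
5 | (2Z,6E)-3-methyl-8-oxoocta-2,6-dien-1-yl acetate | O=C/C=C/CC/C(C)=C\COC(C)=O | intermediate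
6 | (2Z,6Z)-7-iodo-3-methyl-8-oxoocta-2,6-dien-1-yl acetate | O=C/C(I)=C/CC/C(C)=C\COC(C)=O | intermediate
7 | (2Z,6Z)-8-hydroxy-7-iodo-3-methylocta-2,6-dien-1-yl acetate | OC/C(I)=C/CC/C(C)=C\COC(C)=O | intermediate
8 | (2Z,6Z)-8-[(tert-butyldiphenylsilyl)oxy]-7-iodo-3-methylocta-2,6-dien-1-yl acetate | CC(C)(C)[Si](OC/C(I)=C/CC/C(C)=C\COC(C)=O)(c1ccccc1)c1ccccc1 | intermediate
9 | (4S)-2,2-dimethyl-1,3-dioxolane-4-carbaldehyde, (S)-glyceraldehyde acetonide | CC1(C)OC[C@@H](C=O)O1 | starting material
10 | (2Z,6Z)-8-[(tert-butyldiphenylsilyl)oxy]-7-{(R)-[(4S)-2,2-dimethyl-1,3-dioxolan-4-yl](hydroxy)methyl}-3-methylocta-2,6-dien-1-yl acetate (9R alcohol, 8,9-anti, C2 cis to C9) | CC(C)(C)[Si](OC/C(=C/CC/C(C)=C\COC(C)=O)[C@@H](O)[C@@H]1COC(C)(C)O1)(c1ccccc1)c1ccccc1 | intermediate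
11 | (2R)-2-methylbutanoic acid | CC[C@@H](C)C(=O)O | starting material
12 | O9-[(2R)-2-methylbutanoate] of 10 (9R, dioxolane 4S, O6 acetate, O14 TBDPS, C4=C5 Z, C2 cis to C9) | CC(C)(C)[Si](OC/C(=C/CC/C(C)=C\COC(C)=O)[C@@H](OC(=O)[C@H](C)CC)[C@@H]1COC(C)(C)O1)(c1ccccc1)c1ccccc1 | intermediate
13 | primary allylic alcohol, 12 with free 6-OH | CC(C)(C)[Si](OC/C(=C/CC/C(C)=C\CO)[C@@H](OC(=O)[C@H](C)CC)[C@@H]1COC(C)(C)O1)(c1ccccc1)c1ccccc1 | intermediate
14 | (Z)-enal, C6 aldehyde from 13 | CC(C)(C)[Si](OC/C(=C/CC/C(C)=C\C=O)[C@@H](OC(=O)[C@H](C)CC)[C@@H]1COC(C)(C)O1)(c1ccccc1)c1ccccc1 | intermediate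
15 | (6S)-vinyl carbinol, C6 bearing OH and the vinyl group C7=CH2 (9R, dioxolane 4S) | CC(C)(C)[Si](OC/C(=C/CC/C(C)=C\[C@@H](O)C=C)[C@@H](OC(=O)[C@H](C)CC)[C@@H]1COC(C)(C)O1)(c1ccccc1)c1ccccc1 | intermediate
16 | ethyl 2-[(trimethylsilyl)methyl]prop-2-enoate | CCOC(=O)C(=C)C[Si](C)(C)C | starting material
17 | 2-[(trimethylsilyl)methyl]prop-2-enoic acid | OC(=O)C(=C)C[Si](C)(C)C | intermediate
18 | O6-{2-[(trimethylsilyl)methyl]acrylate} of 15 (6S) | CC(C)(C)[Si](OC/C(=C/CC/C(C)=C\[C@@H](OC(=O)C(=C)C[Si](C)(C)C)C=C)[C@@H](OC(=O)[C@H](C)CC)[C@@H]1COC(C)(C)O1)(c1ccccc1)c1ccccc1 | intermediate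
19 | (5R)-5-substituted 3-[(trimethylsilyl)methyl]furan-2(5H)-one, butenolide O–C6–C7=C11–C12 with C13H2SiMe3, acetonide still in place | CC(C)(C)[Si](OC/C(=C/CC/C(C)=C\[C@H]1OC(=O)C(C[Si](C)(C)C)=C1)[C@@H](OC(=O)[C@H](C)CC)[C@@H]1COC(C)(C)O1)(c1ccccc1)c1ccccc1 | intermediate
20 | terminal 1,2-diol from 19 (acetonide removed) | CC(C)(C)[Si](OC/C(=C/CC/C(C)=C\[C@H]1OC(=O)C(C[Si](C)(C)C)=C1)[C@@H](OC(=O)[C@H](C)CC)[C@@H](O)CO)(c1ccccc1)c1ccccc1 | intermediate
21 | C8 aldehyde, (9R)-α-acyloxy aldehyde tethered to the (5R)-3-[(trimethylsilyl)methyl]butenolide | CC(C)(C)[Si](OC/C(=C/CC/C(C)=C\[C@H]1OC(=O)C(C[Si](C)(C)C)=C1)[C@@H](OC(=O)[C@H](C)CC)C=O)(c1ccccc1)c1ccccc1 | intermediate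
22 | (6R,7R,8S,9R)-macrocycle: trans-fused α-methylene lactone, 8-OH, 9-O-(2R)-2-methylbutanoate, 14-O-TBDPS | C=C1C(=O)O[C@@H]2/C=C(/C)CC/C=C(/CO[Si](c3ccccc3)(c3ccccc3)C(C)(C)C)[C@@H](OC(=O)[C@H](C)CC)[C@@H](O)[C@@H]12 | intermediate
23 | (6R,7R,8S,9R)-14-alcohol | C=C1C(=O)O[C@@H]2/C=C(/C)CC/C=C(/CO)[C@@H](OC(=O)[C@H](C)CC)[C@@H](O)[C@@H]12 | intermediate
24 | CNP0256845.2, (6R,7R,8S,9R)-14-al | C=C1C(=O)O[C@@H]2/C=C(/C)CC/C=C(/C=O)[C@@H](OC(=O)[C@H](C)CC)[C@@H](O)[C@@H]12 | target

Total step count: 17. Longest linear sequence: 16 steps (steps 1–10 and 12–17, from neryl acetate).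

Steps most likely to fail

1. Step 15. The ester-deactivated allylsilane may attack too slowly, so that protodesilylation, cationic attack of the C4=C5 olefin on the activated aldehyde or oligomerisation takes over, or the facial selectivity at C8 may erode. The fallback sets out from 15 and changes the nucleophile to an allylchromium species, followed by a redox correction at C8. Compound 15 is esterified with 2-(bromomethyl)acrylic acid (EDC·HCl, DMAP cat.) to the bromoacrylate ester F1. Ring-closing metathesis as in step 13 gives the 3-(bromomethyl)butenolide F2, and H5IO6 as in step 14 gives the bromo aldehyde F3. A Nozaki–Hiyama–Kishi allylation (CrCl2, THF/DMF, high dilution) closes the same C7–C8 bond through a chromium-bridged chair and is expected to give the 8-epimeric macrocycle F4. Dess–Martin oxidation gives the C8 ketone F5. Luche reduction (NaBH4, CeCl3·7H2O, MeOH, −78 °C), with hydride entering from the ring periphery on the side away from C10, should return to the route at 22.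

2. Step 10. Ligand control may be insufficient on the hindered β,β-disubstituted (Z)-enal, and the enal may isomerise from Z to E under the Lewis-acidic zinc species. The fallback sets out from 14. Fast, unselective addition of vinylmagnesium bromide with CeCl3 at −78 °C gives 15 together with the (6R)-epimer F6, which are diastereomers and can be separated. F6 is recycled by Dess–Martin oxidation to the cross-conjugated dienone F7 and reduction with (R)-2-methyl-CBS-oxazaborolidine and catecholborane (vinyl as the small group). This comes back to the route at 15.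

3. Step 6. The oxidative addition of the hindered trisubstituted vinyl iodide may be slow, and the Felkin–Anh preference of the alkenylchromium addition may be poor. The fallback sets out from 8 and moves the stereocontrol from C–C bond formation to a ketone reduction. The coupling is run without regard to selectivity, and the mixture of 10 and the (9S)-epimer F8 is oxidised with Dess–Martin periodinane to the enone F9. Chelation-controlled reduction with Zn(BH4)2 (Et2O, −20 °C; zinc bridging the ketone and the α-oxygen of the dioxolane) should give the 8,9-anti alcohol. This comes back to the route at 10.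

Further compounds
F1 | step 15 | O6-[2-(bromomethyl)acrylate] of 15 | CC(C)(C)[Si](OC/C(=C/CC/C(C)=C\[C@@H](OC(=O)C(=C)CBr)C=C)[C@@H](OC(=O)[C@H](C)CC)[C@@H]1COC(C)(C)O1)(c1ccccc1)c1ccccc1
F2 | step 15 | (5R)-3-(bromomethyl)furan-2(5H)-one analogue of 19 | CC(C)(C)[Si](OC/C(=C/CC/C(C)=C\[C@H]1OC(=O)C(CBr)=C1)[C@@H](OC(=O)[C@H](C)CC)[C@@H]1COC(C)(C)O1)(c1ccccc1)c1ccccc1
F3 | step 15 | C8 aldehyde analogue of 21 with C13H2Br | CC(C)(C)[Si](OC/C(=C/CC/C(C)=C\[C@H]1OC(=O)C(CBr)=C1)[C@@H](OC(=O)[C@H](C)CC)C=O)(c1ccccc1)c1ccccc1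
F4 | step 15 | (8R)-epimer of 22 | C=C1C(=O)O[C@@H]2/C=C(/C)CC/C=C(/CO[Si](c3ccccc3)(c3ccccc3)C(C)(C)C)[C@@H](OC(=O)[C@H](C)CC)[C@H](O)[C@@H]12
F5 | step 15 | C8 ketone corresponding to 22 | C=C1C(=O)O[C@@H]2/C=C(/C)CC/C=C(/CO[Si](c3ccccc3)(c3ccccc3)C(C)(C)C)[C@@H](OC(=O)[C@H](C)CC)C(=O)[C@@H]12
F6 | step 10 | (6R)-epimer of 15 | CC(C)(C)[Si](OC/C(=C/CC/C(C)=C\[C@H](O)C=C)[C@@H](OC(=O)[C@H](C)CC)[C@@H]1COC(C)(C)O1)(c1ccccc1)c1ccccc1
F7 | step 10 | cross-conjugated dienone (C6 ketone) from F6 | CC(C)(C)[Si](OC/C(=C/CC/C(C)=C\C(=O)C=C)[C@@H](OC(=O)[C@H](C)CC)[C@@H]1COC(C)(C)O1)(c1ccccc1)c1ccccc1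
F8 | step 6 | (9S)-epimer of 10 | CC(C)(C)[Si](OC/C(=C/CC/C(C)=C\COC(C)=O)[C@H](O)[C@@H]1COC(C)(C)O1)(c1ccccc1)c1ccccc1
F9 | step 6 | enone (C9 ketone) from 10 and F8 | CC(C)(C)[Si](OC/C(=C/CC/C(C)=C\COC(C)=O)C(=O)[C@@H]1COC(C)(C)O1)(c1ccccc1)c1ccccc1
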